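**Retrosynthetic overview**

1. Numbering: C1 = methyl-bearing ring-fusion carbon, C2/C3 = cyclopentane CH2, C4 = isopropyl carbinol, C5 = ring-fusion CH, C6 = acyloxy CH, C7 = CH2, C8 = formyl-bearing alkene carbon, C9 = alkene CH, C10 = CH2 on C1, C14 = CHO, C15 = CH3. The target goes back to diol enal 24 (C6–O acylation last) and, by ester-to-enal adjustment at C14, to hydroxy ester 21.
2. The C4 carbinol comes from isopropylcerium addition to C4 ketone 20; the C4 oxygen and the trans C5–H come from hydroboration of the C4=C5 alkene of 17 on the face opposite C15.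
3. Key disconnection C5–C6: ring-fusion carbon C5 is bonded directly to the oxygen-bearing C6 of the seven-membered ring. C5, as an alkenylchromium made from the enol triflate of a cyclopentanone carbonyl, therefore adds to a C6 aldehyde; this closes the seven-membered ring onto the existing five-membered ring and leaves C4=C5 for the later oxygenation.
4. Cyclisation precursor 14 comes from an E-selective Horner–Wadsworth–Emmons olefination (C8=C9) of C9 aldehyde 8 (ozonolysis of an allyl group) with phosphonate 12, which carries C6 as an acetal.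
5. The quaternary C1 stereocentre comes from Pd-catalysed decarboxylative asymmetric allylation of β-keto ester 3 (from diallyl adipate). Ring order: five-membered ring in step 1, seven-membered ring in step 8.

Key step: step 8

Remark (assumptions): β denotes the face of the C15 methyl and α the opposite face; the (R)-PHOX ligand is assumed to give (R)-4 by analogy with the six-membered-ring series, and the antipodal ligand is to be used if the sign of 4 proves opposite.

**Route**

Step 1
Reactants: 1 diallyl adipate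
Product: 3 allyl 1-methyl-2-oxocyclopentane-1-carboxylate (racemic), via sodium enolate 2 (not isolated)
Conditions: NaH (1.05 equiv), THF, 0 → 40 °C; then MeI, rt
Reagents that add atoms: iodomethane, CI
Why: Dieckmann condensation closes the five-membered ring and leaves the β-keto ester as its sodium enolate, which is C-methylated in the same flask (β-keto ester alkylation) to give the quaternary carbon as a racemate that step 2 converts into one enantiomer.

Step 2
Reactants: 3 allyl 1-methyl-2-oxocyclopentane-1-carboxylate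
Product: 4 (2R)-2-methyl-2-(prop-2-en-1-yl)cyclopentan-1-one
Conditions: Pd2(dba)3 (2.5 mol %), (R)-(CF3)3-t-Bu-PHOX (6 mol %), toluene, 25 °C
Reagents that add atoms: none
Why: Decarboxylative asymmetric allylic alkylation (Tsuji–Trost type): ionisation and loss of CO2 give a Pd(π-allyl)–enolate pair, so both enantiomers of 3 converge and the chiral PHOX ligand decides which enolate face is allylated, setting quaternary C1 as (R); the electron-poor ligand is chosen because five-membered ketones are the less selective substrate class.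

Step 3
Reactants: 4 (2R)-2-methyl-2-(prop-2-en-1-yl)cyclopentan-1-one
Product: 6 (5R)-5-methyl-5-(prop-2-en-1-yl)cyclopent-1-en-1-yl trifluoromethanesulfonate, via potassium enolate 5 (not isolated)
Conditions: KHMDS, THF, −78 °C; then PhNTf2, −78 → 0 °C
Reagents that add atoms: N-phenylbis(trifluoromethanesulfonimide), O=S(=O)(N(c1ccccc1)S(=O)(=O)C(F)(F)F)C(F)(F)F
Why: Enol triflate formation: only one α-carbon of the ketone carries hydrogen, so enolisation and O-sulfonylation are regiodefined and C1 is not touched.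

Step 4
Reactants: 6 (5R)-5-methyl-5-(prop-2-en-1-yl)cyclopent-1-en-1-yl trifluoromethanesulfonate
Product: 8 (5R)-5-methyl-5-(2-oxoethyl)cyclopent-1-en-1-yl trifluoromethanesulfonate, via ozonide 7 (not isolated)
Conditions: O3, CH2Cl2, −78 °C, Sudan Red 7B as end-point indicator; then PPh3, −78 °C → rt
Reagents that add atoms: ozone, [O-][O+]=O
Why: Ozonolysis with reductive work-up: the monosubstituted alkene reacts much faster with ozone than the electron-poor enol triflate double bond, and the indicator stops the reaction before the latter is attacked.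

Step 5
Reactants: 9 triethyl phosphonoacetate; 10 bromoacetaldehyde diethyl acetal
Product: 12 ethyl 2-(diethoxyphosphoryl)-4,4-diethoxybutanoate, via sodium phosphonate 11 (not isolated)
Conditions: NaH, DMF, 0 °C → rt; then 10, NaI (cat.), 90 °C
Reagents that add atoms: none
Why: SN2 C-alkylation of the stabilised phosphonoacetate anion, with iodide catalysis and heat to overcome the low reactivity of the α-alkoxy bromide; mono-alkylation is favoured by the hindered product anion.

Step 6
Reactants: 8 (5R)-5-methyl-5-(2-oxoethyl)cyclopent-1-en-1-yl trifluoromethanesulfonate; 12 ethyl 2-(diethoxyphosphoryl)-4,4-diethoxybutanoate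
Product: 13 ethyl (2E)-2-(2,2-diethoxyethyl)-4-[(1R)-1-methyl-2-(trifluoromethanesulfonyloxy)cyclopent-2-en-1-yl]but-2-enoate
Conditions: LiCl, DBU, MeCN, 0 °C → rt
Reagents that add atoms: none
Why: Horner–Wadsworth–Emmons olefination under mild LiCl/amine conditions: α-substituted diethyl phosphonoacetates and unbranched aldehydes give mainly the E-enoate (ester trans to C10, hence C7 and C10 cis as the ring closure requires), the Z isomer is removed by chromatography, and the mild base spares the aldehyde and the enol triflate.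

Step 7
Reactants: 13 ethyl (2E)-2-(2,2-diethoxyethyl)-4-[(1R)-1-methyl-2-(trifluoromethanesulfonyloxy)cyclopent-2-en-1-yl]but-2-enoate
Product: 14 ethyl (2E)-4-[(1R)-1-methyl-2-(trifluoromethanesulfonyloxy)cyclopent-2-en-1-yl]-2-(2-oxoethyl)but-2-enoate
Conditions: TFA–H2O (1:1), CHCl3, 0 °C; crude aldehyde used at once
Reagents that add atoms: water, O
Why: Acid-catalysed acetal hydrolysis: the enol triflate and the ester are stable to cold aqueous acid, and short contact at 0 °C without chromatography should keep the β,γ-unsaturated aldehyde from moving into conjugation.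

Step 8
Reactants: 14 ethyl (2E)-4-[(1R)-1-methyl-2-(trifluoromethanesulfonyloxy)cyclopent-2-en-1-yl]-2-(2-oxoethyl)but-2-enoate
Product: 16 ethyl (4S,8aR)-4-hydroxy-8a-methyl-1,2,4,5,8,8a-hexahydroazulene-6-carboxylate (C6–OH; C4=C5; C8=C9 ester), via alkenylchromium(III) species 15 (not isolated)
Conditions: CrCl2 (6 equiv), NiCl2 (0.1 equiv), degassed DMF, slow addition of 14 to 0.005 M, 25 °C; aqueous work-up
Reagents that add atoms: none
Why: NiCl2 is reduced by Cr(II) to Ni(0), which inserts into the C5–OTf bond, transmetallation gives alkenylchromium(III) 15, and this adds through a closed, Cr–O-bound transition state to the C6 aldehyde before the chromium alkoxide is hydrolysed on work-up. The closest known reaction type is the intramolecular Nozaki–Hiyama–Kishi coupling of alkenyl triflates or iodides with aldehydes to form carbocycles. The seven-membered ring (C1, C5–C10) closes by 7-exo-trig attack of C5 on the formyl carbon, the cis relation of C7 and C10 across the C8=C9 enoate holding the aldehyde within reach of C5. The new stereocentre C6 is controlled by quaternary C1 through a chair-like cycloheptene transition state: C10 leaves C1 on the face opposite C15, C7 follows on that face, and the chromium-bound oxygen turns toward the open C4–H side of C5 and not toward C1, which places C6–H next to C15 and should give the (6S) carbinol. The step needs chemoselectivity for the aldehyde over the enoate, which the low reactivity of alkenylchromium(III) toward esters secures, and it needs the β,γ-unsaturated aldehyde to survive, which the neutral medium secures. High dilution favours ring closure over intermolecular addition.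

Step 9
Reactants: 16 ethyl (4S,8aR)-4-hydroxy-8a-methyl-1,2,4,5,8,8a-hexahydroazulene-6-carboxylate
Product: 17 ethyl (4S,8aR)-4-[(tert-butyldimethylsilyl)oxy]-8a-methyl-1,2,4,5,8,8a-hexahydroazulene-6-carboxylate
Conditions: TBSOTf, 2,6-lutidine, CH2Cl2, −78 → 0 °C
Reagents that add atoms: tert-butyldimethylsilyl trifluoromethanesulfonate, CC(C)(C)[Si](C)(C)OS(=O)(=O)C(F)(F)F
Why: Silylation of the hindered secondary allylic alcohol with the silyl triflate masks O6 against borane, the oxidant, the organocerium reagent and DIBAL-H in steps 10–13 without touching C6.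

Step 10
Reactants: 17 ethyl (4S,8aR)-4-[(tert-butyldimethylsilyl)oxy]-8a-methyl-1,2,4,5,8,8a-hexahydroazulene-6-carboxylate
Product: 19 ethyl (3R,3aR,4S,8aR)-4-[(tert-butyldimethylsilyl)oxy]-3-hydroxy-8a-methyl-1,2,3,3a,4,5,8,8a-octahydroazulene-6-carboxylate (4α-OH and 5α-H; trans ring fusion), via C4 alkylborane 18 (not isolated)
Conditions: BH3·THF, THF, 0 °C → rt; then NaBO3·4H2O, H2O, rt
Reagents that add atoms: sodium perborate, [Na+].[Na+].O[B-]1(O)OO[B-](O)(O)OO1
Why: Hydroboration–oxidation: boron adds to the less substituted C4 and hydrogen to C5, syn and from the α face opposite the axial-like C15 methyl on the adjacent quaternary C1 (as with cyclopentene double bonds next to an angular methyl in hydrindane and steroid systems), which sets C5–H trans to C15 (C4 is set too but is erased in step 11), while the electron-poor conjugated C8=C9 alkene and the ester react much more slowly with borane.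

Step 11
Reactants: 19 ethyl (3R,3aR,4S,8aR)-4-[(tert-butyldimethylsilyl)oxy]-3-hydroxy-8a-methyl-1,2,3,3a,4,5,8,8a-octahydroazulene-6-carboxylate
Product: 20 ethyl (3aS,4S,8aR)-4-[(tert-butyldimethylsilyl)oxy]-8a-methyl-3-oxo-1,2,3,3a,4,5,8,8a-octahydroazulene-6-carboxylate
Conditions: Dess–Martin periodinane, NaHCO3, CH2Cl2, 0 °C → rt; crude ketone used directly
Reagents that add atoms: none
Why: Dess–Martin oxidation under buffered, non-basic conditions gives the C4 ketone without epimerising the now enolisable C5–H or eliminating the β-silyloxy group.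

Step 12
Reactants: 20 ethyl (3aS,4S,8aR)-4-[(tert-butyldimethylsilyl)oxy]-8a-methyl-3-oxo-1,2,3,3a,4,5,8,8a-octahydroazulene-6-carboxylate
Product: 21 ethyl (3R,3aS,4S,8aR)-4-[(tert-butyldimethylsilyl)oxy]-3-hydroxy-8a-methyl-3-(propan-2-yl)-1,2,3,3a,4,5,8,8a-octahydroazulene-6-carboxylate (4β-OH, 4α-isopropyl)
Conditions: iPrMgCl, anhydrous CeCl3, THF, −78 °C; then 20, −78 °C; aq. NH4Cl
Reagents that add atoms: isopropylmagnesium chloride, CC(C)[Mg]Cl
Why: Organocerium 1,2-addition: the weakly basic isopropylcerium reagent adds without enolisation (C5 epimerisation, loss of silanol) or β-hydride reduction and attacks C4 from the α face, past the small C5–H and away from the β C15 methyl and the β-oriented C5–C6 branch, which sets C4 with OH β (cis to C15), the ketone being far more reactive than the hindered enoate at −78 °C.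

Step 13
Reactants: 21 ethyl (3R,3aS,4S,8aR)-4-[(tert-butyldimethylsilyl)oxy]-3-hydroxy-8a-methyl-3-(propan-2-yl)-1,2,3,3a,4,5,8,8a-octahydroazulene-6-carboxylate
Product: 22 (3R,3aS,4S,8aR)-4-[(tert-butyldimethylsilyl)oxy]-6-(hydroxymethyl)-8a-methyl-3-(propan-2-yl)-1,2,3,3a,4,5,8,8a-octahydroazulen-3-ol
Conditions: DIBAL-H (4 equiv), CH2Cl2, −78 °C; Rochelle salt work-up
Reagents that add atoms: none
Why: DIBAL-H 1,2-reduction of the α,β-unsaturated ester gives the C14 allylic alcohol without conjugate reduction, the extra hydride covering the free tertiary alcohol.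

Step 14
Reactants: 22 (3R,3aS,4S,8aR)-4-[(tert-butyldimethylsilyl)oxy]-6-(hydroxymethyl)-8a-methyl-3-(propan-2-yl)-1,2,3,3a,4,5,8,8a-octahydroazulen-3-ol
Product: 23 (3R,3aS,4S,8aR)-6-(hydroxymethyl)-8a-methyl-3-(propan-2-yl)-1,2,3,3a,4,5,8,8a-octahydroazulene-3,4-diol
Conditions: TBAF, THF, rt → 45 °C
Reagents that add atoms: none
Why: Fluoride-mediated desilylation frees C6–OH at a stage where no base-sensitive enal is yet present; the Si–O bond is cleaved, so C6 keeps its configuration.

Step 15
Reactants: 23 (3R,3aS,4S,8aR)-6-(hydroxymethyl)-8a-methyl-3-(propan-2-yl)-1,2,3,3a,4,5,8,8a-octahydroazulene-3,4-diol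
Product: 24 (3R,3aS,4S,8aR)-3,4-dihydroxy-8a-methyl-3-(propan-2-yl)-1,2,3,3a,4,5,8,8a-octahydroazulene-6-carbaldehyde
Conditions: activated MnO2, CH2Cl2, rt
Reagents that add atoms: none
Why: Manganese dioxide oxidises only the allylic primary alcohol to the enal and leaves the saturated secondary C6–OH and the tertiary C4–OH untouched.

Step 16
Reactants: 25 4-hydroxybenzoic acid
Product: 27 4-[(tert-butyldimethylsilyl)oxy]benzoic acid, via bis-silyl derivative 26 (not isolated)
Conditions: TBSCl (2.5 equiv), imidazole, DMF, rt; then AcOH–THF–H2O, rt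
Reagents that add atoms: tert-butyldimethylsilyl chloride, CC(C)(C)[Si](C)(C)Cl
Why: Silylation of both the phenol and the acid, followed by selective hydrolysis of the far more labile silyl ester, leaves the aryl silyl ether in place.

Step 17
Reactants: 24 (3R,3aS,4S,8aR)-3,4-dihydroxy-8a-methyl-3-(propan-2-yl)-1,2,3,3a,4,5,8,8a-octahydroazulene-6-carbaldehyde; 27 4-[(tert-butyldimethylsilyl)oxy]benzoic acid
Product: 28 (3R,3aS,4S,8aR)-6-formyl-3-hydroxy-8a-methyl-3-(propan-2-yl)-1,2,3,3a,4,5,8,8a-octahydroazulen-4-yl 4-[(tert-butyldimethylsilyl)oxy]benzoate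
Conditions: EDC·HCl, DMAP, CH2Cl2, rt
Reagents that add atoms: none
Why: Steglich esterification: the carbodiimide-activated acid acylates the secondary C6–OH under DMAP catalysis with retention at C6 (the C6–O bond is not broken), while the tertiary C4–OH does not react and the enal is not affected.

Step 18
Reactants: 28 (3R,3aS,4S,8aR)-6-formyl-3-hydroxy-8a-methyl-3-(propan-2-yl)-1,2,3,3a,4,5,8,8a-octahydroazulen-4-yl 4-[(tert-butyldimethylsilyl)oxy]benzoate
Product: 29 (3R,3aS,4S,8aR)-6-formyl-3-hydroxy-8a-methyl-3-(propan-2-yl)-1,2,3,3a,4,5,8,8a-octahydroazulen-4-yl 4-hydroxybenzoate (target)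
Conditions: TBAF, AcOH (1:1), THF, 0 °C
Reagents that add atoms: none
Why: Buffered fluoride cleaves the labile aryl silyl ether within minutes and leaves the secondary benzoate, the enal and the tertiary alcohol unchanged.

**Compound list**

1 | diallyl adipate (diprop-2-en-1-yl hexanedioate) | C=CCOC(=O)CCCCC(=O)OCC=C | starting material
2 | sodium enolate of allyl 2-oxocyclopentane-1-carboxylate | [Na+].[O-]C1=C(C(=O)OCC=C)CCC1 | intermediate (not isolated)
3 | allyl 1-methyl-2-oxocyclopentane-1-carboxylate (racemic) | C=CCOC(=O)C1(C)CCCC1=O | intermediate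
4 | (2R)-2-methyl-2-(prop-2-en-1-yl)cyclopentan-1-one | C=CC[C@@]1(C)CCCC1=O | intermediate
5 | potassium (5R)-5-methyl-5-(prop-2-en-1-yl)cyclopent-1-en-1-olate | C=CC[C@@]1(C)CCC=C1[O-].[K+] | intermediate (not isolated)
6 | (5R)-5-methyl-5-(prop-2-en-1-yl)cyclopent-1-en-1-yl trifluoromethanesulfonate | C=CC[C@@]1(C)CCC=C1OS(=O)(=O)C(F)(F)F | intermediate
7 | (5R)-5-methyl-5-[(1,2,4-trioxolan-3-yl)methyl]cyclopent-1-en-1-yl trifluoromethanesulfonate (ozonide, mixture at the trioxolane carbon) | C1OC(C[C@@]2(C)CCC=C2OS(=O)(=O)C(F)(F)F)OO1 | intermediate (not isolated)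
8 | (5R)-5-methyl-5-(2-oxoethyl)cyclopent-1-en-1-yl trifluoromethanesulfonate | O=CC[C@@]1(C)CCC=C1OS(=O)(=O)C(F)(F)F | intermediate
9 | triethyl phosphonoacetate | CCOC(=O)CP(=O)(OCC)OCC | starting material
10 | bromoacetaldehyde diethyl acetal (2-bromo-1,1-diethoxyethane) | CCOC(CBr)OCC | starting material
11 | sodium salt of triethyl phosphonoacetate | [Na+].CCOC(=O)[CH-]P(=O)(OCC)OCC | intermediate (not isolated)
12 | ethyl 2-(diethoxyphosphoryl)-4,4-diethoxybutanoate (racemic) | CCOC(=O)C(CC(OCC)OCC)P(=O)(OCC)OCC | intermediate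
13 | ethyl (2E)-2-(2,2-diethoxyethyl)-4-[(1R)-1-methyl-2-(trifluoromethanesulfonyloxy)cyclopent-2-en-1-yl]but-2-enoate | CCOC(=O)/C(CC(OCC)OCC)=C/C[C@@]1(C)CCC=C1OS(=O)(=O)C(F)(F)F | intermediate
14 | ethyl (2E)-4-[(1R)-1-methyl-2-(trifluoromethanesulfonyloxy)cyclopent-2-en-1-yl]-2-(2-oxoethyl)but-2-enoate | CCOC(=O)/C(CC=O)=C/C[C@@]1(C)CCC=C1OS(=O)(=O)C(F)(F)F | intermediate
15 | C5 alkenylchromium(III) dichloride derived from 14 | CCOC(=O)/C(CC=O)=C/C[C@@]1(C)CCC=C1[Cr](Cl)Cl | intermediate (not isolated)
16 | ethyl (4S,8aR)-4-hydroxy-8a-methyl-1,2,4,5,8,8a-hexahydroazulene-6-carboxylate | CCOC(=O)C1=CC[C@@]2(C)CCC=C2[C@@H](O)C1 | intermediate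
17 | ethyl (4S,8aR)-4-[(tert-butyldimethylsilyl)oxy]-8a-methyl-1,2,4,5,8,8a-hexahydroazulene-6-carboxylate | CCOC(=O)C1=CC[C@@]2(C)CCC=C2[C@@H](O[Si](C)(C)C(C)(C)C)C1 | intermediate
18 | C4 alkylborane from 17 (4α-boryl, 5α-H) | CCOC(=O)C1=CC[C@@]2(C)CC[C@@H](B)[C@@H]2[C@@H](O[Si](C)(C)C(C)(C)C)C1 | intermediate (not isolated)
19 | ethyl (3R,3aR,4S,8aR)-4-[(tert-butyldimethylsilyl)oxy]-3-hydroxy-8a-methyl-1,2,3,3a,4,5,8,8a-octahydroazulene-6-carboxylate | CCOC(=O)C1=CC[C@@]2(C)CC[C@@H](O)[C@@H]2[C@@H](O[Si](C)(C)C(C)(C)C)C1 | intermediate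
20 | ethyl (3aS,4S,8aR)-4-[(tert-butyldimethylsilyl)oxy]-8a-methyl-3-oxo-1,2,3,3a,4,5,8,8a-octahydroazulene-6-carboxylate | CCOC(=O)C1=CC[C@@]2(C)CCC(=O)[C@@H]2[C@@H](O[Si](C)(C)C(C)(C)C)C1 | intermediate
21 | ethyl (3R,3aS,4S,8aR)-4-[(tert-butyldimethylsilyl)oxy]-3-hydroxy-8a-methyl-3-(propan-2-yl)-1,2,3,3a,4,5,8,8a-octahydroazulene-6-carboxylate | CCOC(=O)C1=CC[C@@]2(C)CC[C@@](O)(C(C)C)[C@@H]2[C@@H](O[Si](C)(C)C(C)(C)C)C1 | intermediate
22 | (3R,3aS,4S,8aR)-4-[(tert-butyldimethylsilyl)oxy]-6-(hydroxymethyl)-8a-methyl-3-(propan-2-yl)-1,2,3,3a,4,5,8,8a-octahydroazulen-3-ol | OCC1=CC[C@@]2(C)CC[C@@](O)(C(C)C)[C@@H]2[C@@H](O[Si](C)(C)C(C)(C)C)C1 | intermediate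
23 | (3R,3aS,4S,8aR)-6-(hydroxymethyl)-8a-methyl-3-(propan-2-yl)-1,2,3,3a,4,5,8,8a-octahydroazulene-3,4-diol | OCC1=CC[C@@]2(C)CC[C@@](O)(C(C)C)[C@@H]2[C@@H](O)C1 | intermediate
24 | (3R,3aS,4S,8aR)-3,4-dihydroxy-8a-methyl-3-(propan-2-yl)-1,2,3,3a,4,5,8,8a-octahydroazulene-6-carbaldehyde | O=CC1=CC[C@@]2(C)CC[C@@](O)(C(C)C)[C@@H]2[C@@H](O)C1 | intermediate
25 | 4-hydroxybenzoic acid | OC(=O)c1ccc(O)cc1 | starting material
26 | tert-butyldimethylsilyl 4-[(tert-butyldimethylsilyl)oxy]benzoate | CC(C)(C)[Si](C)(C)OC(=O)c1ccc(O[Si](C)(C)C(C)(C)C)cc1 | intermediate (not isolated)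
27 | 4-[(tert-butyldimethylsilyl)oxy]benzoic acid | OC(=O)c1ccc(O[Si](C)(C)C(C)(C)C)cc1 | intermediate
28 | (3R,3aS,4S,8aR)-6-formyl-3-hydroxy-8a-methyl-3-(propan-2-yl)-1,2,3,3a,4,5,8,8a-octahydroazulen-4-yl 4-[(tert-butyldimethylsilyl)oxy]benzoate | O=CC1=CC[C@@]2(C)CC[C@@](O)(C(C)C)[C@@H]2[C@@H](OC(=O)c3ccc(O[Si](C)(C)C(C)(C)C)cc3)C1 | intermediate
29 | (3R,3aS,4S,8aR)-6-formyl-3-hydroxy-8a-methyl-3-(propan-2-yl)-1,2,3,3a,4,5,8,8a-octahydroazulen-4-yl 4-hydroxybenzoate | CC(C)[C@]1(O)CC[C@]2(C)CC=C(C=O)C[C@H](OC(=O)c3ccc(O)cc3)[C@H]21 | target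

**Step count and risks**

Total step count: 18. Longest linear sequence: 16 steps (steps 1–4, 6–15, 17, 18).

Step 8 (most likely to fail). Closure of the seven-membered ring at the hindered C5 alkenyl metal may be slower than protonolysis of the carbon–metal bond or intermolecular addition, and the face selectivity at the aldehyde may be weak. The fallback sets out from triflate 6 and phosphonate 12 and comes back at 16; it keeps the C5–C6 bond formation but closes the ring at C8=C9 by metathesis. Phosphonate 12 is methylenated with aqueous formaldehyde and K2CO3 (HWE) to ethyl 2-(2,2-diethoxyethyl)prop-2-enoate F1, and the acetal is hydrolysed as in step 7 to ethyl 2-methylidene-4-oxobutanoate F2. Intermolecular Ni/Cr coupling of 6 with F2 should give ethyl 4-hydroxy-2-methylidene-4-[(5R)-5-methyl-5-(prop-2-en-1-yl)cyclopent-1-en-1-yl]butanoate F3 as both C6 epimers. Ring-closing metathesis (Grubbs second-generation catalyst, CH2Cl2, 40 °C) between the allyl group and the acrylate then forms the seven-membered ring and gives 16 together with its C6 epimer, ethyl (4R,8aR)-4-hydroxy-8a-methyl-1,2,4,5,8,8a-hexahydroazulene-6-carboxylate F4. The unwanted epimer F4 (also if it arises in step 8 itself) is oxidised with Dess–Martin periodinane to ethyl (8aR)-8a-methyl-4-oxo-1,2,4,5,8,8a-hexahydroazulene-6-carboxylate F5 and reduced under reagent control (Corey–Bakshi–Shibata reduction, (R)-catalyst, catecholborane, −78 °C) to 16.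

Step 10. Borane may be delivered to the β face (syn to C15) if the folded seven-membered ring shields the α face, which would give the cis ring fusion, and excess borane may begin to reduce the enoate. The fallback sets out from 17 and comes back at 20; it replaces the syn addition by an overall anti addition, so that the same face preference leads to the trans fusion. mCPBA (NaHCO3, CH2Cl2, 0 °C) epoxidises the electron-rich C4=C5 alkene on the β face to give ethyl (4S,8aR)-4-[(tert-butyldimethylsilyl)oxy]-3,3a-epoxy-8a-methyl-1,2,3,3a,4,5,8,8a-octahydroazulene-6-carboxylate (β-epoxide) F6. Cp2TiCl (from Cp2TiCl2 and Zn) with 1,4-cyclohexadiene opens the epoxide homolytically at the more substituted C5, and the planar C5 radical should take up hydrogen on the α face, opposite the vicinal titanium alkoxide and C15. This gives the 4β-alcohol with 5α-H, the C4 epimer of 19, F7, which Dess–Martin oxidation converts into 20.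

Step 7. During the acidic hydrolysis the C8=C9 double bond may migrate into conjugation with the new aldehyde, or the doubly activated C7 methylene may enolise and the aldehyde decompose. The fallback sets out from 8 and 9 and comes back at 14; it reaches the aldehyde by a neutral oxidation instead of an acidic unmasking. Phosphonate 9 is alkylated with (2-iodoethoxy)(tert-butyl)dimethylsilane (NaH, DMF) to ethyl 4-[(tert-butyldimethylsilyl)oxy]-2-(diethoxyphosphoryl)butanoate F8. HWE olefination with 8 (LiCl, DBU, MeCN) gives ethyl (2E)-2-{2-[(tert-butyldimethylsilyl)oxy]ethyl}-4-[(1R)-1-methyl-2-(trifluoromethanesulfonyloxy)cyclopent-2-en-1-yl]but-2-enoate F9. HF·pyridine in THF/pyridine at 0 °C then frees ethyl (2E)-2-(2-hydroxyethyl)-4-[(1R)-1-methyl-2-(trifluoromethanesulfonyloxy)cyclopent-2-en-1-yl]but-2-enoate F10, which is oxidised at once with Dess–Martin periodinane and NaHCO3 to 14.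

**Further compounds**

F1 | step 8 | ethyl 2-(2,2-diethoxyethyl)prop-2-enoate | C=C(CC(OCC)OCC)C(=O)OCC
F2 | step 8 | ethyl 2-methylidene-4-oxobutanoate | C=C(CC=O)C(=O)OCC
F3 | step 8 | ethyl 4-hydroxy-2-methylidene-4-[(5R)-5-methyl-5-(prop-2-en-1-yl)cyclopent-1-en-1-yl]butanoate (both C6 epimers) | C=CC[C@@]1(C)CCC=C1C(O)CC(=C)C(=O)OCC
F4 | step 8 | ethyl (4R,8aR)-4-hydroxy-8a-methyl-1,2,4,5,8,8a-hexahydroazulene-6-carboxylate (C6 epimer of 16) | CCOC(=O)C1=CC[C@@]2(C)CCC=C2[C@H](O)C1
F5 | step 8 | ethyl (8aR)-8a-methyl-4-oxo-1,2,4,5,8,8a-hexahydroazulene-6-carboxylate | CCOC(=O)C1=CC[C@@]2(C)CCC=C2C(=O)C1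
F6 | step 10 | ethyl (4S,8aR)-4-[(tert-butyldimethylsilyl)oxy]-3,3a-epoxy-8a-methyl-1,2,3,3a,4,5,8,8a-octahydroazulene-6-carboxylate (epoxide on the β face) | CCOC(=O)C1=CC[C@@]2(C)CC[C@@H]3O[C@]23[C@@H](O[Si](C)(C)C(C)(C)C)C1
F7 | step 10 | ethyl 4-[(tert-butyldimethylsilyl)oxy]-3-hydroxy-8a-methyl-1,2,3,3a,4,5,8,8a-octahydroazulene-6-carboxylate, C4 epimer of 19 (4β-OH, 5α-H) | CCOC(=O)C1=CC[C@@]2(C)CC[C@H](O)[C@@H]2[C@@H](O[Si](C)(C)C(C)(C)C)C1
F8 | step 7 | ethyl 4-[(tert-butyldimethylsilyl)oxy]-2-(diethoxyphosphoryl)butanoate | CCOC(=O)C(CCO[Si](C)(C)C(C)(C)C)P(=O)(OCC)OCC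
F9 | step 7 | ethyl (2E)-2-{2-[(tert-butyldimethylsilyl)oxy]ethyl}-4-[(1R)-1-methyl-2-(trifluoromethanesulfonyloxy)cyclopent-2-en-1-yl]but-2-enoate | CCOC(=O)/C(CCO[Si](C)(C)C(C)(C)C)=C/C[C@@]1(C)CCC=C1OS(=O)(=O)C(F)(F)F
F10 | step 7 | ethyl (2E)-2-(2-hydroxyethyl)-4-[(1R)-1-methyl-2-(trifluoromethanesulfonyloxy)cyclopent-2-en-1-yl]but-2-enoate | CCOC(=O)/C(CCO)=C/C[C@@]1(C)CCC=C1OS(=O)(=O)C(F)(F)F
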